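## Retrosynthetic overview
1. The quinone is made last, by oxidative demethylation of a 2'-hydroxy-3',4',5'-trimethoxyisoflavan. Only ring B carries a free OH, so ring A is not oxidised.
2. The pyran ring and the C3–aryl bond form in one electrochemical step from an acyclic (S)-1-aryl-3-aryloxypropan-2-ol. Anodic Ph3P activation is followed by a 1,2-aryl shift through a phenonium ion (inversion at C3), then Friedel–Crafts closure of C4–C4a.
3. The alcohol comes from ortho-lithiated MOM-protected 2,3,4-trimethoxyphenol and an (S)-aryl glycidyl ether.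
4. The glycidyl ether comes from the same phenol and (R)-epichlorohydrin, which supplies the only stereocentre.
5. Ring order: both benzene rings are bought, the pyran ring closes in step 4, and the quinone forms in step 5.

Assumption: 2,3,4-trimethoxyphenol is bought as a catalogue compound. C3 of the target reads as (S) from the given SMILES.

## Route

Step 1
Reactants: 1 2,3,4-trimethoxyphenol; 2 (R)-epichlorohydrin
Product: 4 (S)-2-[(2,3,4-trimethoxyphenoxy)methyl]oxirane, via (R)-1-chloro-3-(2,3,4-trimethoxyphenoxy)propan-2-ol 3 (not isolated)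
Conditions: 2 (2 equiv), NaOH (1.2 equiv), H2O, N2, 5 °C to rt, 24 h
Reagents that add atoms: none
Why: The phenoxide opens the epoxide of 2 at its CH2 end and the alkoxide of 3 closes onto CH2Cl (epoxide opening then Williamson-type closure), so no bond at the stereocentre is touched, (R)-2 becomes (S)-4 only because the CIP ranks of the two CH2 groups swap, and the low temperature suppresses direct chloride displacement that would erode ee.

Step 2
Reactants: 1 2,3,4-trimethoxyphenol
Product: 5 1-(methoxymethoxy)-2,3,4-trimethoxybenzene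
Conditions: MOMCl, iPr2NEt, CH2Cl2, 0 °C to rt
Reagents that add atoms: chloromethyl methyl ether (MOMCl), COCCl
Why: This is standard phenol O-alkylation (MOM protection), and it masks the one oxygen that later distinguishes ring B from ring A while providing the directing group for step 3.

Step 3
Reactants: 5 1-(methoxymethoxy)-2,3,4-trimethoxybenzene; 4 (S)-2-[(2,3,4-trimethoxyphenoxy)methyl]oxirane
Product: 7 (S)-1-[2-(methoxymethoxy)-3,4,5-trimethoxyphenyl]-3-(2,3,4-trimethoxyphenoxy)propan-2-ol, via [2-(methoxymethoxy)-3,4,5-trimethoxyphenyl]lithium 6 (not isolated)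
Conditions: 5 (1.4 equiv), n-BuLi (1.3 equiv), THF, 0 °C, 1 h; −78 °C, 4 (1.0 equiv), then BF3·OEt2 (1.3 equiv), 30 min; aq. NaHCO3
Reagents that add atoms: none
Why: Directed ortho-metalation next to OMOM followed by BF3-assisted SN2 opening of the terminal epoxide at CH2 leaves the C–O stereocentre untouched, and minor lithiation next to the 4-OMe would not matter because that regioisomer leads to the same quinone.

Step 4
Reactants: 7 (S)-1-[2-(methoxymethoxy)-3,4,5-trimethoxyphenyl]-3-(2,3,4-trimethoxyphenoxy)propan-2-ol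
Product: 10 (3S)-6,7,8-trimethoxy-3-[2-(methoxymethoxy)-3,4,5-trimethoxyphenyl]chromane, via {[(2S)-1-[2-(methoxymethoxy)-3,4,5-trimethoxyphenyl]-3-(2,3,4-trimethoxyphenoxy)propan-2-yl]oxy}triphenylphosphonium bistriflimide 8 (not isolated), via ring-B phenonium (spiro[2.5]octadienyl) bistriflimide 9 (not isolated)
Conditions: PPh3 (1.2 equiv), 2,6-lutidinium NTf2 (1.5 equiv, 0.1 M), CH2Cl2, undivided cell, graphite(+)/Pt(−), +1.0 V vs Ag/AgCl (about 2.4 F/mol), 0 °C; current off, add HFIP (equal volume), 40 °C, 3 h
Reagents that add atoms: none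
Why: Proposed new method: PPh3 (Ep about 1.0 V) is oxidised below the tetraalkoxyarenes (about 1.2 V), its radical cation is trapped by the OH of 7, and the second anodic electron transfer outruns β-scission of the phosphoranyl radical, so 8 accumulates as a cation pool while lutidinium is reduced to H2 at the cathode; with no external nucleophile present, warming in HFIP lets the ortho/para-dialkoxy-activated ring B expel Ph3P=O from the rear (Ar1-3 participation, forming C3–C1' with clean inversion) to give 9, whose CH2 terminus is opened 6-exo by the only free ortho carbon of ring A (forming C4–C4a, six-ring Friedel–Crafts closure being favoured over five-ring attack at C3), which leaves C3 as (S), and the product never sees the anode; the closest known reaction types are anodic Ph3P/alcohol activation to alkoxyphosphonium salts followed by SN2 with heteroatom nucleophiles, and solvolytic phenonium 1,2-aryl shifts or phenonium Friedel–Crafts alkylations in HFIP.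

Step 5
Reactants: 10 (3S)-6,7,8-trimethoxy-3-[2-(methoxymethoxy)-3,4,5-trimethoxyphenyl]chromane
Product: 12 abruquinone B, via 2,3,4-trimethoxy-6-[(3S)-6,7,8-trimethoxychroman-3-yl]phenol 11 (not isolated)
Conditions: p-TsOH·H2O (0.2 equiv), MeOH, 50 °C; evaporate; PhI(OAc)2 (1.1 equiv), MeCN/H2O 4:1, 0 °C, 30 min
Reagents that add atoms: water, O
Why: Acid-catalysed acetal exchange frees the phenol, and hypervalent-iodine oxidative demethylation of the 4-methoxyphenol (water adds at the OMe-bearing para carbon and MeOH leaves) gives the p-quinone selectively because only ring B has a free OH, while the weakly acidic medium avoids quinone-methide tautomerisation at C3.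

## Compound list
1 | 2,3,4-trimethoxyphenol | COc1ccc(O)c(OC)c1OC | starting material
2 | (R)-epichlorohydrin | ClC[C@H]1CO1 | starting material
3 | (R)-1-chloro-3-(2,3,4-trimethoxyphenoxy)propan-2-ol | COc1ccc(OC[C@@H](O)CCl)c(OC)c1OC | intermediate
4 | (S)-2-[(2,3,4-trimethoxyphenoxy)methyl]oxirane | COc1ccc(OC[C@@H]2CO2)c(OC)c1OC | intermediate
5 | 1-(methoxymethoxy)-2,3,4-trimethoxybenzene | COCOc1ccc(OC)c(OC)c1OC | intermediate
6 | [2-(methoxymethoxy)-3,4,5-trimethoxyphenyl]lithium | [Li]c1cc(OC)c(OC)c(OC)c1OCOC | intermediate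
7 | (S)-1-[2-(methoxymethoxy)-3,4,5-trimethoxyphenyl]-3-(2,3,4-trimethoxyphenoxy)propan-2-ol | COc1ccc(OC[C@@H](O)Cc2cc(OC)c(OC)c(OC)c2OCOC)c(OC)c1OC | intermediate
8 | (S)-alkoxytriphenylphosphonium bistriflimide of 7 | COc1ccc(OC[C@@H](O[P+](c3ccccc3)(c3ccccc3)c3ccccc3)Cc2cc(OC)c(OC)c(OC)c2OCOC)c(OC)c1OC.O=S(=O)([N-]S(=O)(=O)C(F)(F)F)C(F)(F)F | intermediate
9 | phenonium bistriflimide: ring B spiro-fused to a cyclopropane made of C3 and C4, C3 inverted, drawn as the para-oxocarbenium form and as the rotamer with OMOM anti to the CH2OAr arm (the spiro centre is lost on opening) | COc1ccc(OC[C@H]2C[C@@]23C=C(OC)C(=[O+]C)C(OC)=C3OCOC)c(OC)c1OC.O=S(=O)([N-]S(=O)(=O)C(F)(F)F)C(F)(F)F | intermediate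
10 | (3S)-6,7,8-trimethoxy-3-[2-(methoxymethoxy)-3,4,5-trimethoxyphenyl]chromane | COCOc1c(OC)c(OC)c(OC)cc1[C@H]2COc3c(cc(OC)c(OC)c3OC)C2 | intermediate
11 | 2,3,4-trimethoxy-6-[(3S)-6,7,8-trimethoxychroman-3-yl]phenol | COc1cc([C@H]2COc3c(cc(OC)c(OC)c3OC)C2)c(O)c(OC)c1OC | intermediate
12 | abruquinone B, 2,3-dimethoxy-5-[(3S)-6,7,8-trimethoxychroman-3-yl]-1,4-benzoquinone | COC1=C(OC)C(=O)C([C@H]2COc3c(cc(OC)c(OC)c3OC)C2)=CC1=O | target

## Step count and risks
Total steps: 5. Longest linear sequence: 4 (1 → 5 → 7 → 10 → 12, or 1 and 2 → 4 → 7 → 10 → 12).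

**Step 4 (the new step).**
- Risks:
  - the arenes are oxidised or phosphonylated instead of PPh3;
  - the ortho-OMOM oxygen attacks C3 to give a 2-substituted dihydrobenzofuran;
  - 9 is opened at C3 to give a five-membered ring;
  - 8 undergoes E2 elimination.
- Fallback (known chemistry, ring first and aryl second). It sets out from 4 and 6 and returns at 10.
  - Compound 4 is cyclised by 6-endo epoxide–arene Friedel–Crafts alkylation (HFIP, 50 °C) to (S)-6,7,8-trimethoxychroman-3-ol F1, with the C–O stereocentre untouched.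
  - F1 is converted with TsCl/pyridine into (S)-6,7,8-trimethoxychroman-3-yl tosylate F2.
  - F2 is displaced with SN2 inversion by lithium bis[2-(methoxymethoxy)-3,4,5-trimethoxyphenyl]cuprate F3, made from 6 and CuI in Et2O/THF at −20 °C to rt.
  - The inversion occurs at the same carbon and in the same sense as in the main route, so the same (S)-10 results.

**Step 3.**
- Risks:
  - BF3 cyclises the electron-rich glycidyl ether 4 or strips the MOM group;
  - the ArLi/BF3 pair decomposes before C–C bond formation.
- Fallback (site-defined organomagnesium, no Lewis acid). It sets out from 1 and returns at 7.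
  - NBS in MeCN at 0 °C gives 6-bromo-2,3,4-trimethoxyphenol F4.
  - MOMCl/iPr2NEt gives 1-bromo-2-(methoxymethoxy)-3,4,5-trimethoxybenzene F5.
  - Mg/LiCl in THF gives [2-(methoxymethoxy)-3,4,5-trimethoxyphenyl]magnesium bromide F6.
  - F6 opens 4 at the terminal carbon with CuI (10 mol %) at −30 to 0 °C.

**Step 5.**
- Risks:
  - iodine(III) attacks ring A;
  - an o-quinone forms;
  - the telescoped acid carries over into the oxidation.
- Fallback (anhydrous two-stage route through a ketal). It sets out from 10 and returns at 12.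
  - The MOM group is removed as before and 11 is isolated.
  - Compound 11 is oxidised anodically in MeOH (C(+)/Pt(−), LiClO4, 2,6-lutidine, phenol-selective potential about +0.8 V) to the quinone monoketal 4,4,5,6-tetramethoxy-2-[(3S)-6,7,8-trimethoxychroman-3-yl]cyclohexa-2,5-dien-1-one F7.
  - F7 is hydrolysed with dilute aqueous AcOH at rt.

## Further compounds
F1 | step 4 | (S)-6,7,8-trimethoxychroman-3-ol | COc1cc2C[C@H](O)COc2c(OC)c1OC
F2 | step 4 | (S)-6,7,8-trimethoxychroman-3-yl 4-methylbenzenesulfonate | COc1cc2C[C@H](OS(=O)(=O)c3ccc(C)cc3)COc2c(OC)c1OC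
F3 | step 4 | lithium bis[2-(methoxymethoxy)-3,4,5-trimethoxyphenyl]cuprate | [Li+].COCOc1c([Cu-]c2cc(OC)c(OC)c(OC)c2OCOC)cc(OC)c(OC)c1OC
F4 | step 3 | 6-bromo-2,3,4-trimethoxyphenol | COc1cc(Br)c(O)c(OC)c1OC
F5 | step 3 | 1-bromo-2-(methoxymethoxy)-3,4,5-trimethoxybenzene | COCOc1c(Br)cc(OC)c(OC)c1OC
F6 | step 3 | [2-(methoxymethoxy)-3,4,5-trimethoxyphenyl]magnesium bromide | COCOc1c([Mg]Br)cc(OC)c(OC)c1OC
F7 | step 5 | 4,4,5,6-tetramethoxy-2-[(3S)-6,7,8-trimethoxychroman-3-yl]cyclohexa-2,5-dien-1-one | COC1=C(OC)C(OC)(OC)C=C([C@H]2COc3c(cc(OC)c(OC)c3OC)C2)C1=O
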